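**Plan**

- Retrosynthesis first removes the C3' bromine (placed last, ortho to the ring-B hydroxyl), then masks both phenols as methyl ethers and takes off the C4'/C5' bromines of ring B, leaving 1,5-dibromo-2-methoxy-3-(2-methoxyphenoxy)benzene.
- Ring A of that ether (C1 O, C2 Br, C3 H, C4 Br, C5 H, C6 ether O) is cut at C1–C6 and C4–C5. C1–C4 are C3–C6 of a 4,6-dibromo-3-methoxy-2-pyrone, and C5/C6 are the two carbons of (2-methoxyphenoxy)acetylene.
- Forward: the pyrone comes from 3-hydroxy-2-pyrone (dibromination, O-methylation) and the alkynyl ether from guaiacol and trichloroethylene. Ring B is bought as guaiacol; ring A is built by [4+2] cycloaddition and CO2 loss.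
- Ring B is then brominated para to both oxygens, the methyl ethers are cleaved, and the last bromine is delivered ortho to the ring-B hydroxyl.
- The target has no stereocentre. Only regiochemistry must be controlled: by alkyne polarisation in the cycloaddition and by oxygen directing effects in the brominations.

Key step: step 5

Remark: ring A is the 3,5-dibromo-2-hydroxyphenoxy ring (C1 OH, C2 and C4 Br, C6 ether O) and ring B the tribromophenol ring (C1' ether O, C2' OH, C3'–C5' Br); bromination of the dienol 3-hydroxy-2-pyrone is assumed to follow the ortho/para-type orientation (C4, then C6).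

**Route**

Step 1
Reactants: 1 3-hydroxy-2H-pyran-2-one
Product: 3 4,6-dibromo-3-hydroxy-2H-pyran-2-one, via 4-bromo-3-hydroxy-2H-pyran-2-one 2 (not isolated)
Conditions: Br2 (2.1 equiv), AcOH, 15 °C to rt
Reagents that add atoms: bromine, BrBr
Why: Electrophilic bromination of a cyclic dienol, in which the C3 hydroxyl activates C4 (vinylogous ortho position) and, through the diene, C6 (vinylogous para position), so two successive substitutions should place bromine on exactly these carbons.

Step 2
Reactants: 3 4,6-dibromo-3-hydroxy-2H-pyran-2-one
Product: 4 4,6-dibromo-3-methoxy-2H-pyran-2-one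
Conditions: Me3SiCHN2 (1.5 equiv), PhMe/MeOH 4:1, 0 °C; AcOH quench
Reagents that add atoms: (trimethylsilyl)diazomethane, C[Si](C)(C)C=[N+]=[N-]
Why: O-Methylation of an acidic enol by a diazoalkane under neutral conditions, chosen because no base or strong nucleophile is present that could add to the C6–Br terminus, a vinylogous acyl bromide.

Step 3
Reactants: 5 guaiacol (2-methoxyphenol); 6 trichloroethylene
Product: 8 1-{[(E)-1,2-dichloroethenyl]oxy}-2-methoxybenzene, via dichloroacetylene 7 (not isolated)
Conditions: K2CO3 (1.5 equiv), DMF, 70 °C
Reagents that add atoms: none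
Why: Base-induced loss of HCl from trichloroethylene gives dichloroacetylene in the flask, and anti addition of the phenoxide across it (the standard elimination–addition vinylation of phenols) should give the E-dichlorovinyl ether.

Step 4
Reactants: 8 1-{[(E)-1,2-dichloroethenyl]oxy}-2-methoxybenzene
Product: 11 1-(ethynyloxy)-2-methoxybenzene, via chloroethynyl ether 9 (not isolated), via lithium acetylide 10 (not isolated)
Conditions: n-BuLi (2.3 equiv), Et2O, −78 to −40 °C; then H2O, −78 °C; cold extraction, used at once as a PhMe solution
Reagents that add atoms: none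
Why: Dehydrochlorination by the first equivalent of n-butyllithium and chlorine–lithium exchange by the second give the lithium acetylide, which water protonates to the terminal alkynyl ether (the established dichlorovinyl-ether route to ynol ethers); the aryl group has no β-hydrogen, so retro-ene fragmentation to a ketene is not available.

Step 5
Reactants: 4 4,6-dibromo-3-methoxy-2H-pyran-2-one; 11 1-(ethynyloxy)-2-methoxybenzene
Product: 13 1,5-dibromo-2-methoxy-3-(2-methoxyphenoxy)benzene, via bicyclic lactone 12 (not isolated)
Conditions: 11 (2 equiv, in two portions), PhMe, 90 °C, sealed tube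
Reagents that add atoms: none
Why: The ynol ether is polarised so that its terminal carbon is the nucleophilic end, and in an inverse-electron-demand [4+2] cycloaddition it should bond to pyrone C6, the δ-carbon of the dienyl lactone that carries the larger terminal LUMO coefficient and a bromine, while the oxygen-bearing alkyne carbon bonds to C3; the 2-oxabicyclo[2.2.2]octadienone 12 formed in this way then loses CO2 by retro-[4+2] cycloreversion. The closest known reaction type is the Diels–Alder/retro-Diels–Alder benzannulation of halogenated 2-pyrones with alkynes, and the orientation matches that of 3-halo-2-pyrones with enol ethers, where the oxygenated carbon ends up next to pyrone C3. Ring A closes as a six-membered carbocycle by intermolecular cycloaddition, both new bonds (C1–C6 and C4–C5) forming in the same event, and it becomes aromatic through the CO2 extrusion without any oxidant. No stereocentre is carried forward, since both bridgeheads of 12 turn into sp2 carbons. The step needs regioselectivity (aryloxy carbon to C3, not C6), which the matched polarisation of the two partners should secure, and chemoselectivity for cycloaddition over self-oligomerisation of the alkyne, which portionwise addition of an excess of 11 addresses. The two bromines lower the pyrone LUMO and are carried unchanged to C2 and C4, the pyrone methoxy becomes the C1 oxygen and the alkynyl ether oxygen becomes the diaryl ether bridge.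

Step 6
Reactants: 13 1,5-dibromo-2-methoxy-3-(2-methoxyphenoxy)benzene
Product: 15 1,5-dibromo-3-(4,5-dibromo-2-methoxyphenoxy)-2-methoxybenzene, via ring-B monobromide 14 (not isolated)
Conditions: Br2 (2.05 equiv), CH2Cl2/AcOH, 0 °C to rt
Reagents that add atoms: bromine, BrBr
Why: Electrophilic aromatic bromination of a catechol diether, which should take bromine para to each oxygen (C5' para to the methoxy first, then C4' para to the aryloxy oxygen, the pattern by which veratrole gives its 4,5-dibromide), while ring A is deactivated by two bromines and its open positions are flanked.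

Step 7
Reactants: 15 1,5-dibromo-3-(4,5-dibromo-2-methoxyphenoxy)-2-methoxybenzene
Product: 17 2,4-dibromo-6-(4,5-dibromo-2-hydroxyphenoxy)phenol, via bis(aryloxydibromoborane) 16 (not isolated)
Conditions: BBr3 (3 equiv), CH2Cl2, −78 °C to rt; then H2O, 0 °C
Reagents that add atoms: none
Why: Lewis-acid cleavage of both aryl methyl ethers (bromide attacks the methyl group of the boron-complexed ether), a reaction to which the diaryl ether bridge and the aryl bromides are inert.

Step 8
Reactants: 17 2,4-dibromo-6-(4,5-dibromo-2-hydroxyphenoxy)phenol
Product: 18 2,3,4-tribromo-6-(3,5-dibromo-2-hydroxyphenoxy)phenol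
Conditions: Br2 (1.0 equiv), AcOH, rt
Reagents that add atoms: bromine, BrBr
Why: Phenol-directed electrophilic bromination, in which C3' is the only unsubstituted position in the molecule that is ortho or para to a free hydroxyl, so one equivalent should be delivered there.

**Compound list**

1 | 3-hydroxy-2H-pyran-2-one | OC1=CC=COC1=O | starting material
2 | 4-bromo-3-hydroxy-2H-pyran-2-one | OC1=C(Br)C=COC1=O | intermediate (not isolated)
3 | 4,6-dibromo-3-hydroxy-2H-pyran-2-one | OC1=C(Br)C=C(Br)OC1=O | intermediate
4 | 4,6-dibromo-3-methoxy-2H-pyran-2-one | COC1=C(Br)C=C(Br)OC1=O | intermediate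
5 | guaiacol (2-methoxyphenol) | COc1ccccc1O | starting material
6 | trichloroethylene | ClC=C(Cl)Cl | starting material
7 | dichloroacetylene | ClC#CCl | intermediate (not isolated)
8 | 1-{[(E)-1,2-dichloroethenyl]oxy}-2-methoxybenzene | COc1ccccc1O/C(Cl)=C\Cl | intermediate
9 | 1-[(chloroethynyl)oxy]-2-methoxybenzene | COc1ccccc1OC#CCl | intermediate (not isolated)
10 | lithium (2-methoxyphenoxy)acetylide | COc1ccccc1OC#C[Li] | intermediate (not isolated)
11 | 1-(ethynyloxy)-2-methoxybenzene | COc1ccccc1OC#C | intermediate
12 | 1,5-dibromo-4-methoxy-8-(2-methoxyphenoxy)-2-oxabicyclo[2.2.2]octa-5,7-dien-3-one (racemic) | BrC12OC(=O)C(OC)(C(Br)=C1)C(Oc1ccccc1OC)=C2 | intermediate (not isolated)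
13 | 1,5-dibromo-2-methoxy-3-(2-methoxyphenoxy)benzene | COc1ccccc1Oc1cc(Br)cc(Br)c1OC | intermediate
14 | 1,5-dibromo-3-(5-bromo-2-methoxyphenoxy)-2-methoxybenzene | COc1ccc(Br)cc1Oc1cc(Br)cc(Br)c1OC | intermediate (not isolated)
15 | 1,5-dibromo-3-(4,5-dibromo-2-methoxyphenoxy)-2-methoxybenzene | COc1cc(Br)c(Br)cc1Oc1cc(Br)cc(Br)c1OC | intermediate
16 | bis(dibromoboryl) ether of 17 (each phenolic oxygen as O–BBr2) | BrB(Br)Oc1cc(Br)c(Br)cc1Oc1cc(Br)cc(Br)c1OB(Br)Br | intermediate (not isolated)
17 | 2,4-dibromo-6-(4,5-dibromo-2-hydroxyphenoxy)phenol | Oc1cc(Br)c(Br)cc1Oc1cc(Br)cc(Br)c1O | intermediate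
18 | 2,3,4-tribromo-6-(3,5-dibromo-2-hydroxyphenoxy)phenol | Oc1c(Br)cc(Br)cc1Oc1cc(Br)c(Br)c(Br)c1O | target

**Count and risks**

Total steps: 8. Longest linear sequence: 6 steps (1, 2, 5, 6, 7, 8; the guaiacol branch 3, 4, 5–8 is equally long).

Steps most likely to fail:

1. Step 5. The electron-rich alkyne may oligomerise faster than a sluggish cycloaddition proceeds, or bond formation may occur with the reverse orientation (aryloxy carbon to C6). The fallback sets out from guaiacol 5 and returns at 13, building the diaryl ether by substitution instead of cycloaddition. SNAr of 5 on 2-fluorobenzaldehyde (K2CO3, DMF, 120 °C) should give 2-(2-methoxyphenoxy)benzaldehyde F1. Baeyer–Villiger oxidation (mCPBA, CH2Cl2) should give 2-(2-methoxyphenoxy)phenyl formate F2, and mild hydrolysis (K2CO3, MeOH/H2O) 2-(2-methoxyphenoxy)phenol F3. Phenol-selective bromination with benzyltrimethylammonium tribromide (2.05 equiv, CH2Cl2/MeOH, rt) should pass through 4-bromo-2-(2-methoxyphenoxy)phenol F4 to 2,4-dibromo-6-(2-methoxyphenoxy)phenol F5. O-Methylation (MeI, K2CO3, acetone) then gives 13.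

2. Step 4. The terminal alkynyl ether may be lost by oligomerisation or hydration during work-up and concentration, and ring lithiation ortho to the methoxy group may compete. The fallback sets out from 8 and returns at 11, storing the alkyne in silyl-capped form. The lithium acetylide 10 generated as before (via 9) is trapped with iPr3SiCl to give triisopropyl[(2-methoxyphenoxy)ethynyl]silane F6, which can be purified and kept. Bu4NF (THF, 0 °C) releases 11 in small batches immediately before the cycloaddition.

3. Step 6. Site selectivity may erode in the second bromination (attack at C3' or C6' instead of C4'), and over-bromination may spill onto ring A. The fallback sets out from 13 and returns at 18, letting the free hydroxyl direct first. BBr3 (CH2Cl2, then H2O) should cleave both methyl ethers through the bis(dibromoboryl) ether F7 to give 2,4-dibromo-6-(2-hydroxyphenoxy)phenol F8. Br2 (2 equiv, AcOH) should brominate ring B para and then ortho to its hydroxyl, through 2,4-dibromo-6-(5-bromo-2-hydroxyphenoxy)phenol F9, to give the symmetric 2,2'-oxybis(4,6-dibromophenol) F10. One further equivalent of Br2 (AcOH, gentle warming) should enter para to the ether oxygen, as the third halogen does in the exhaustive halogenation of guaiacol. Both rings of F10 are equivalent, so either one leads to 18.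

Further compounds
F1 | step 5 | 2-(2-methoxyphenoxy)benzaldehyde | COc1ccccc1Oc1ccccc1C=O
F2 | step 5 | 2-(2-methoxyphenoxy)phenyl formate | COc1ccccc1Oc1ccccc1OC=O
F3 | step 5 | 2-(2-methoxyphenoxy)phenol | COc1ccccc1Oc1ccccc1O
F4 | step 5 | 4-bromo-2-(2-methoxyphenoxy)phenol | COc1ccccc1Oc1cc(Br)ccc1O
F5 | step 5 | 2,4-dibromo-6-(2-methoxyphenoxy)phenol | COc1ccccc1Oc1cc(Br)cc(Br)c1O
F6 | step 4 | triisopropyl[(2-methoxyphenoxy)ethynyl]silane | COc1ccccc1OC#C[Si](C(C)C)(C(C)C)C(C)C
F7 | step 6 | bis(dibromoboryl) ether of 2,4-dibromo-6-(2-hydroxyphenoxy)phenol | BrB(Br)Oc1ccccc1Oc1cc(Br)cc(Br)c1OB(Br)Br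
F8 | step 6 | 2,4-dibromo-6-(2-hydroxyphenoxy)phenol | Oc1ccccc1Oc1cc(Br)cc(Br)c1O
F9 | step 6 | 2,4-dibromo-6-(5-bromo-2-hydroxyphenoxy)phenol | Oc1ccc(Br)cc1Oc1cc(Br)cc(Br)c1O
F10 | step 6 | 2,2'-oxybis(4,6-dibromophenol) | Oc1c(Br)cc(Br)cc1Oc1cc(Br)cc(Br)c1O
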